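**Retrosynthetic overview**

1. Feature: N1 bridges C2 and C6 of an unbranched C22 chain (piperidine N1/C2–C6; methyl C1 on C2, OH on C3; chain C7–C22 with OH on C10 and C21). This is the pattern of a 2,6-diketone aminated at its methyl-ketone end.
2. Last disconnection: the C6–H bond, by cis-selective hydrogenation of a C6=N imine, with loss of three benzyl ethers in the same operation.
3. Key disconnection: N1–C2 and N1=C6, by (R)-selective transaminase amination of the C2 methyl ketone of a 3-benzyloxy-2,6-diketone and spontaneous condensation onto C6. This forms the only ring.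
4. Diketone: C6–C7 by Weinreb ketone synthesis between a C1–C6 amide and a C7–C22 Grignard reagent. C3 comes from (S)-5-oxotetrahydrofuran-2-carboxylic acid and C2 is masked as a dimethyl ketal.
5. C7–C22 fragment: (S)-propylene oxide plus undecenyl Grignard sets C21; epoxidation and hydrolytic kinetic resolution set C10; vinyl Grignard opening, hydroboration and bromination finish it.

Key step: step 16

Remark: carbons are numbered C1 (ring methyl) to C22 along the chain; the (R)-selective transaminase is taken to be a commercial enzyme of the ATA-117 type.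

**Route**

Step 1
Reactants: 1 (S)-5-oxotetrahydrofuran-2-carboxylic acid
Product: 2 (S)-5-oxotetrahydrofuran-2-carbonyl chloride
Conditions: (COCl)2 (1.2 equiv), DMF (cat.), CH2Cl2, 0 °C → rt; evaporate, use crude
Reagents that add atoms: oxalyl chloride, ClC(=O)C(Cl)=O
Why: Acid chloride formation through the Vilsmeier-type chloroiminium species is neutral enough to leave the lactone and the α-stereocentre untouched.

Step 2
Reactants: 2 (S)-5-oxotetrahydrofuran-2-carbonyl chloride
Product: 3 (S)-5-acetyldihydrofuran-2(3H)-one
Conditions: MeZnCl (1.2 equiv), Pd(PPh3)4 (3 mol %), THF, 0 °C → rt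
Reagents that add atoms: methylzinc chloride, C[Zn]Cl
Why: Negishi acylation (oxidative addition of zerovalent palladium into C–Cl, transmetalation from zinc, reductive elimination) should give the methyl ketone, because the organozinc adds neither to the lactone nor to the new ketone and is too weakly basic to enolise the stereocentre.

Step 3
Reactants: 3 (S)-5-acetyldihydrofuran-2(3H)-one
Product: 4 (S)-5-(1,1-dimethoxyethyl)dihydrofuran-2(3H)-one
Conditions: MeOSiMe3 (2.5 equiv), Me3SiOTf (5 mol %), CH2Cl2, −78 → 0 °C; pyridine quench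
Reagents that add atoms: methoxytrimethylsilane, CO[Si](C)(C)C
Why: Noyori ketalisation under aprotic conditions masks the methyl ketone without opening the lactone, and from here on the stereocentre is no longer α to a carbonyl, so the basic steps ahead cannot epimerise it.

Step 4
Reactants: 4 (S)-5-(1,1-dimethoxyethyl)dihydrofuran-2(3H)-one
Product: 5 (S)-4-hydroxy-N,5,5-trimethoxy-N-methylhexanamide
Conditions: MeNH(OMe)·HCl (1.5 equiv), iPrMgCl (3.0 equiv), THF, −20 → 0 °C; aq. NH4Cl; used at once
Reagents that add atoms: N,O-dimethylhydroxylamine hydrochloride, CNOC.Cl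
Why: Weinreb aminolysis of the lactone by the magnesium amide is driven by formation of the ring-opened magnesium alkoxide, and the non-Lewis-acidic reagent should leave the acyclic ketal intact.

Step 5
Reactants: 5 (S)-4-hydroxy-N,5,5-trimethoxy-N-methylhexanamide
Product: 6 (S)-4-(benzyloxy)-N,5,5-trimethoxy-N-methylhexanamide
Conditions: NaH (1.2 equiv), BnBr (1.3 equiv), Bu4NI (cat.), THF/DMF (4:1), 0 °C → rt
Reagents that add atoms: benzyl bromide, BrCc1ccccc1
Why: Williamson etherification of the sodium alkoxide should outrun relactonisation, because under basic conditions the alkoxide is a far better leaving group than the N-methoxy-N-methylamide anion and the tetrahedral adduct reverts to the open amide.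

Step 6
Reactants: 7 11-bromoundec-1-ene; 8 (S)-propylene oxide
Product: 10 (S)-tetradec-13-en-2-ol, via undec-10-enylmagnesium bromide 9 (not isolated)
Conditions: Mg, THF, 40 °C; then CuI (10 mol %), 8 (1.3 equiv), −30 → 0 °C; aq. NH4Cl
Reagents that add atoms: none
Why: Copper-catalysed Grignard opening of the epoxide occurs by SN2 attack at the unsubstituted carbon, so the C–O bond of the stereocentre is not touched and the (S) configuration becomes C21.

Step 7
Reactants: 10 (S)-tetradec-13-en-2-ol
Product: 11 (S)-13-(benzyloxy)tetradec-1-ene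
Conditions: NaH (1.3 equiv), BnBr (1.3 equiv), Bu4NI (cat.), THF/DMF, 0 °C → rt
Reagents that add atoms: benzyl bromide, BrCc1ccccc1
Why: Williamson etherification of an unhindered secondary alkoxide, with no other reactive group in the molecule.

Step 8
Reactants: 11 (S)-13-(benzyloxy)tetradec-1-ene
Product: 12 2-[(11S)-11-(benzyloxy)dodecyl]oxirane (both epimers at the oxirane carbon)
Conditions: mCPBA (1.3 equiv), NaHCO3, CH2Cl2, 0 °C → rt
Reagents that add atoms: 3-chloroperoxybenzoic acid, OOC(=O)c1cccc(Cl)c1
Why: Prilezhaev epoxidation of the terminal alkene; the remote C21 centre exerts no facial control, so an equal mixture of epimers is expected and is resolved in the next step.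

Step 9
Reactants: 12 2-[(11S)-11-(benzyloxy)dodecyl]oxirane (both epimers)
Product: 13 (2S)-2-[(11S)-11-(benzyloxy)dodecyl]oxirane
Conditions: (S,S)-(salen)Co(OAc) (1 mol %; acetato[(S,S)-N,N'-bis(3,5-di-tert-butylsalicylidene)cyclohexane-1,2-diaminato]cobalt, trivalent cobalt), H2O (0.55 equiv), THF, 0 °C → rt; chromatography
Reagents that add atoms: none
Why: Jacobsen hydrolytic kinetic resolution: the (S,S)-complex hydrolyses (R)-configured 2-alkyloxiranes selectively by cooperative bimetallic activation of epoxide and hydroxide, so the epimer with the (S)-oxirane (future C10) should be recovered and separated from the polar diol, at the cost of at most half the material.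

Step 10
Reactants: 13 (2S)-2-[(11S)-11-(benzyloxy)dodecyl]oxirane; 14 vinylmagnesium bromide
Product: 15 (4S,15S)-15-(benzyloxy)hexadec-1-en-4-ol
Conditions: 14 (2.0 equiv), CuI (10 mol %), THF, −40 → −20 °C; aq. NH4Cl
Reagents that add atoms: none
Why: Copper-catalysed SN2 opening at the terminal oxirane carbon gives the homoallylic alcohol and leaves the C10–O bond, and so its configuration, unchanged.

Step 11
Reactants: 15 (4S,15S)-15-(benzyloxy)hexadec-1-en-4-ol
Product: 16 (4S,15S)-4,15-bis(benzyloxy)hexadec-1-ene
Conditions: NaH (1.3 equiv), BnBr (1.3 equiv), Bu4NI (cat.), THF/DMF, 0 °C → rt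
Reagents that add atoms: benzyl bromide, BrCc1ccccc1
Why: Williamson etherification; the homoallylic alkoxide has no pathway for elimination or migration.

Step 12
Reactants: 16 (4S,15S)-4,15-bis(benzyloxy)hexadec-1-ene
Product: 18 (4S,15S)-4,15-bis(benzyloxy)hexadecan-1-ol, via B-alkyl-9-BBN adduct 17 (not isolated)
Conditions: 9-BBN (1.3 equiv), THF, 0 °C → rt; then 3 M NaOH, 30% H2O2, 0 °C → rt
Reagents that add atoms: hydrogen peroxide, OO
Why: Brown hydroboration–oxidation with the bulky borane places boron on the terminal carbon (anti-Markovnikov), and oxidative 1,2-migration gives the primary alcohol at C7.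

Step 13
Reactants: 18 (4S,15S)-4,15-bis(benzyloxy)hexadecan-1-ol
Product: 19 (4S,15S)-4,15-bis(benzyloxy)-1-bromohexadecane
Conditions: CBr4 (1.3 equiv), PPh3 (1.4 equiv), CH2Cl2, 0 °C
Reagents that add atoms: carbon tetrabromide, BrC(Br)(Br)Br
Why: Appel reaction converts the primary alcohol into the bromide under neutral conditions that benzyl ethers tolerate.

Step 14
Reactants: 19 (4S,15S)-4,15-bis(benzyloxy)-1-bromohexadecane; 6 (S)-4-(benzyloxy)-N,5,5-trimethoxy-N-methylhexanamide
Product: 22 (3S,10S,21S)-3,10,21-tris(benzyloxy)-2,2-dimethoxydocosan-6-one, via alkylmagnesium bromide 20 (not isolated), via magnesium hemiaminal chelate 21 (not isolated)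
Conditions: Mg turnings (activated), THF, 45 °C; then 6 (0.85 equiv), THF, 0 °C; aq. NH4Cl
Reagents that add atoms: none
Why: Weinreb ketone synthesis: the Grignard reagent, whose ether oxygen is too remote for elimination, adds once to give a five-membered magnesium chelate that releases the C6 ketone only on aqueous work-up, while the ketal and ethers are inert.

Step 15
Reactants: 22 (3S,10S,21S)-3,10,21-tris(benzyloxy)-2,2-dimethoxydocosan-6-one
Product: 23 (3S,10S,21S)-3,10,21-tris(benzyloxy)docosane-2,6-dione
Conditions: 0.5 M aq. HCl/THF (1:4), 0 °C → rt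
Reagents that add atoms: water, O
Why: Acid-catalysed ketal hydrolysis; the acyclic dimethyl ketal was chosen because it should cleave under acid mild enough that the 1,5-diketone does not undergo aldol cyclisation and C3, now α to a ketone, is not enolised.

Step 16
Reactants: 23 (3S,10S,21S)-3,10,21-tris(benzyloxy)docosane-2,6-dione
Product: 25 (2R,3S)-3-(benzyloxy)-6-[(4S,15S)-4,15-bis(benzyloxy)hexadecyl]-2-methyl-2,3,4,5-tetrahydropyridine, via open-chain C2 amine 24 (not isolated)
Conditions: ATA-117 ((R)-selective ω-transaminase, lyophilised), pyridoxal 5'-phosphate (1 mM), iPrNH2 (1 M), potassium phosphate buffer (100 mM, pH 7.5–8.0), DMSO (20% v/v), 23 at 10 mM, 30 °C, 24–48 h; extraction at pH 10–11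
Reagents that add atoms: isopropylamine, CC(C)N
Why: In the ping-pong transamination, isopropylamine converts enzyme-bound pyridoxal phosphate into pyridoxamine phosphate (releasing acetone), which condenses with the C2 methyl ketone; a lysine-mediated 1,3-proton shift through the quinonoid and hydrolysis then release the (2R)-amine 24. The closest known reaction type is transaminase monoamination of 1,5-diketones that carry one methyl ketone, followed by spontaneous cyclisation to 2,6-disubstituted 2,3,4,5-tetrahydropyridines; the benzyloxy branch next to the reacting carbonyl is the untested element. The ring closes when the C2 amine adds to the C6 ketone in a 6-exo-trig sense and the carbinolamine loses water to the endocyclic C6=N imine, which also drains the transamination equilibrium. The new C2 stereocentre is fixed by the enzyme alone: the methyl group sits in the small pocket and the C3–C22 chain in the large one, so the quinonoid is protonated from a single face and the amine should be R whatever the configuration at C3. The step needs regioselectivity for C2 over C6, which the substrate secures because C6 is flanked by two chains longer than ethyl and cannot place either in the small pocket. It also needs C3 to survive, which near-neutral pH, modest temperature and the loss of the adjacent carbonyl on amination should ensure.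

Step 17
Reactants: 25 (2R,3S)-3-(benzyloxy)-6-[(4S,15S)-4,15-bis(benzyloxy)hexadecyl]-2-methyl-2,3,4,5-tetrahydropyridine
Product: 27 (2R,3S,6S)-6-[(4S,15S)-4,15-dihydroxyhexadecyl]-2-methylpiperidin-3-ol, via tris(benzyloxy) cis-piperidine 26 (not isolated)
Conditions: H2 (4 bar), Pd(OH)2/C, MeOH, AcOH (5 equiv), rt; then aq. K2CO3
Reagents that add atoms: none
Why: Heterogeneous hydrogenation should deliver hydrogen to the C6=N face opposite the C2 methyl group, setting C6 as S in the 2,6-cis, all-equatorial piperidine, and the same catalyst then hydrogenolyses the three benzyl ethers, with acetic acid keeping the amine from poisoning the palladium surface.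

**Compound list**

1 | (S)-5-oxotetrahydrofuran-2-carboxylic acid | OC(=O)[C@@H]1CCC(=O)O1 | starting material
2 | (S)-5-oxotetrahydrofuran-2-carbonyl chloride | ClC(=O)[C@@H]1CCC(=O)O1 | intermediate
3 | (S)-5-acetyldihydrofuran-2(3H)-one | CC(=O)[C@@H]1CCC(=O)O1 | intermediate
4 | (S)-5-(1,1-dimethoxyethyl)dihydrofuran-2(3H)-one | COC(C)(OC)[C@@H]1CCC(=O)O1 | intermediate
5 | (S)-4-hydroxy-N,5,5-trimethoxy-N-methylhexanamide | CON(C)C(=O)CC[C@H](O)C(C)(OC)OC | intermediate
6 | (S)-4-(benzyloxy)-N,5,5-trimethoxy-N-methylhexanamide | CON(C)C(=O)CC[C@H](OCc1ccccc1)C(C)(OC)OC | intermediate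
7 | 11-bromoundec-1-ene | C=CCCCCCCCCCBr | starting material
8 | (S)-propylene oxide | C[C@H]1CO1 | starting material
9 | undec-10-enylmagnesium bromide | C=CCCCCCCCCC[Mg]Br | intermediate (not isolated)
10 | (S)-tetradec-13-en-2-ol | C[C@H](O)CCCCCCCCCCC=C | intermediate
11 | (S)-13-(benzyloxy)tetradec-1-ene | C[C@H](OCc1ccccc1)CCCCCCCCCCC=C | intermediate
12 | 2-[(11S)-11-(benzyloxy)dodecyl]oxirane, both epimers at the oxirane carbon | C[C@H](OCc1ccccc1)CCCCCCCCCCC1CO1 | intermediate
13 | (2S)-2-[(11S)-11-(benzyloxy)dodecyl]oxirane | C[C@H](OCc1ccccc1)CCCCCCCCCC[C@H]1CO1 | intermediate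
14 | vinylmagnesium bromide | C=C[Mg]Br | starting material
15 | (4S,15S)-15-(benzyloxy)hexadec-1-en-4-ol | C[C@H](OCc1ccccc1)CCCCCCCCCC[C@H](O)CC=C | intermediate
16 | (4S,15S)-4,15-bis(benzyloxy)hexadec-1-ene | C[C@H](OCc1ccccc1)CCCCCCCCCC[C@H](OCc1ccccc1)CC=C | intermediate
17 | 9-[(4R,15S)-4,15-bis(benzyloxy)hexadecyl]-9-borabicyclo[3.3.1]nonane | C[C@H](OCc1ccccc1)CCCCCCCCCC[C@H](OCc1ccccc1)CCCB1C2CCCC1CCC2 | intermediate (not isolated)
18 | (4S,15S)-4,15-bis(benzyloxy)hexadecan-1-ol | C[C@H](OCc1ccccc1)CCCCCCCCCC[C@H](OCc1ccccc1)CCCO | intermediate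
19 | (4S,15S)-4,15-bis(benzyloxy)-1-bromohexadecane | C[C@H](OCc1ccccc1)CCCCCCCCCC[C@H](OCc1ccccc1)CCCBr | intermediate
20 | [(4S,15S)-4,15-bis(benzyloxy)hexadecyl]magnesium bromide | C[C@H](OCc1ccccc1)CCCCCCCCCC[C@H](OCc1ccccc1)CCC[Mg]Br | intermediate (not isolated)
21 | bromomagnesium (3S,10S,21S)-3,10,21-tris(benzyloxy)-2,2-dimethoxy-6-[methoxy(methyl)amino]docosan-6-olate | C[C@H](OCc1ccccc1)CCCCCCCCCC[C@H](OCc1ccccc1)CCCC(O[Mg]Br)(N(C)OC)CC[C@H](OCc1ccccc1)C(C)(OC)OC | intermediate (not isolated)
22 | (3S,10S,21S)-3,10,21-tris(benzyloxy)-2,2-dimethoxydocosan-6-one | C[C@H](OCc1ccccc1)CCCCCCCCCC[C@H](OCc1ccccc1)CCCC(=O)CC[C@H](OCc1ccccc1)C(C)(OC)OC | intermediate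
23 | (3S,10S,21S)-3,10,21-tris(benzyloxy)docosane-2,6-dione | C[C@H](OCc1ccccc1)CCCCCCCCCC[C@H](OCc1ccccc1)CCCC(=O)CC[C@H](OCc1ccccc1)C(C)=O | intermediate (key-step precursor)
24 | (2R,3S,10S,21S)-2-amino-3,10,21-tris(benzyloxy)docosan-6-one | C[C@H](OCc1ccccc1)CCCCCCCCCC[C@H](OCc1ccccc1)CCCC(=O)CC[C@H](OCc1ccccc1)[C@@H](C)N | intermediate (not isolated)
25 | (2R,3S)-3-(benzyloxy)-6-[(4S,15S)-4,15-bis(benzyloxy)hexadecyl]-2-methyl-2,3,4,5-tetrahydropyridine | C[C@H](OCc1ccccc1)CCCCCCCCCC[C@H](OCc1ccccc1)CCCC1=N[C@H](C)[C@@H](OCc2ccccc2)CC1 | intermediate (key-step product)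
26 | (2R,3S,6S)-3-(benzyloxy)-6-[(4S,15S)-4,15-bis(benzyloxy)hexadecyl]-2-methylpiperidine | C[C@H](OCc1ccccc1)CCCCCCCCCC[C@H](OCc1ccccc1)CCC[C@H]1CC[C@H](OCc2ccccc2)[C@@H](C)N1 | intermediate (not isolated)
27 | (2R,3S,6S)-6-[(4S,15S)-4,15-dihydroxyhexadecyl]-2-methylpiperidin-3-ol | C[C@H](O)CCCCCCCCCC[C@H](O)CCC[C@H]1CC[C@H](O)[C@@H](C)N1 | target

**Step count**

Total: 17 steps. Longest linear sequence: 12 steps (steps 6–17, from 11-bromoundec-1-ene and (S)-propylene oxide); the C1–C6 branch (steps 1–5) joins at step 14.

**Steps most likely to fail, with fallbacks**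

Step 16. The enzyme may fail to bind or turn over a methyl ketone that is branched and benzyloxylated at the α-carbon. The very lipophilic substrate may also stay unavailable to the enzyme in buffer, or C3 may epimerise by enolisation or enamine formation in the amine-rich medium. The fallback introduces nitrogen chemically before the chain is attached, setting out from 6 and rejoining the route at 25.
- Mild aqueous acid removes the ketal to give (S)-4-(benzyloxy)-N-methoxy-N-methyl-5-oxohexanamide F1.
- Condensation with (R)-2-methylpropane-2-sulfinamide and Ti(OEt)4 in THF gives (4S)-4-(benzyloxy)-5-{[(R)-tert-butylsulfinyl]imino}-N-methoxy-N-methylhexanamide F2.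
- NaBH4 in THF at −48 °C, which leaves the Weinreb amide alone, should reduce the ketimine under control of the sulfinyl group to (4S,5R)-4-(benzyloxy)-5-{[(R)-tert-butylsulfinyl]amino}-N-methoxy-N-methylhexanamide F3. Should the benzyloxy group override the auxiliary, the (S)-sulfinamide with LiBH(sec-Bu)3 is the other pairing.
- After deprotonation of the N–H with LiN(SiMe3)2, Grignard reagent 20 adds to the Weinreb amide and gives (R)-N-[(2R,3S,10S,21S)-3,10,21-tris(benzyloxy)-6-oxodocosan-2-yl]-2-methylpropane-2-sulfinamide F4.
- HCl in methanol removes the sulfinyl group and, on neutralisation, amine 24 closes to imine 25.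

Step 5. The alkoxide of the γ-hydroxy Weinreb amide may fragment instead of being alkylated, by relactonisation with loss of the amine or by base-induced loss of the N-methoxy group, and alkylation next to the quaternary ketal carbon may be slow. The fallback benzylates before the amide exists, setting out from 4 and rejoining at 6. KOH and BnBr in refluxing toluene open the lactone and alkylate both oxygens to give benzyl (S)-4-(benzyloxy)-5,5-dimethoxyhexanoate F5. The magnesium amide from MeNH(OMe)·HCl and iPrMgCl in THF at −20 °C then converts the ester into 6.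

Step 17. Hydrogen may add to C6=N with poor facial selectivity, because the C3 benzyloxy group lies on the face that must be attacked, and the triple hydrogenolysis may stall through amine poisoning of the catalyst. The fallback separates the two events, setting out from 25 and ending at 27. iBu2AlH in CH2Cl2 at −78 °C reduces the imine by axial hydride delivery, which is expected to give the 2,6-cis piperidine 26, now isolated and purified. Na in liquid NH3/THF at −78 °C then removes the three benzyl groups. No compound outside the list is made (F0).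

**Further compounds**

F1 | step 16 | (S)-4-(benzyloxy)-N-methoxy-N-methyl-5-oxohexanamide | CON(C)C(=O)CC[C@H](OCc1ccccc1)C(C)=O
F2 | step 16 | (4S)-4-(benzyloxy)-5-{[(R)-tert-butylsulfinyl]imino}-N-methoxy-N-methylhexanamide | CON(C)C(=O)CC[C@H](OCc1ccccc1)C(C)=N[S@](=O)C(C)(C)C
F3 | step 16 | (4S,5R)-4-(benzyloxy)-5-{[(R)-tert-butylsulfinyl]amino}-N-methoxy-N-methylhexanamide | CON(C)C(=O)CC[C@H](OCc1ccccc1)[C@@H](C)N[S@](=O)C(C)(C)C
F4 | step 16 | (R)-N-[(2R,3S,10S,21S)-3,10,21-tris(benzyloxy)-6-oxodocosan-2-yl]-2-methylpropane-2-sulfinamide | C[C@H](OCc1ccccc1)CCCCCCCCCC[C@H](OCc1ccccc1)CCCC(=O)CC[C@H](OCc1ccccc1)[C@@H](C)N[S@](=O)C(C)(C)C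
F5 | step 5 | benzyl (S)-4-(benzyloxy)-5,5-dimethoxyhexanoate | O=C(OCc1ccccc1)CC[C@H](OCc1ccccc1)C(C)(OC)OC
F0 | step 17 | none | none
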